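The 2,3-dihydrofuran ring of the target carries a one-carbon branch (CH2OH) on C3 and an aryl group on C2, trans to each other. Both are traced to one carbon bridging C2 and C3 of a flat benzofuran. An enantioselective copper–bis(oxazoline) cyclopropanation with tert-butyl diazoacetate forms the C3–C and C2–C bonds, closes the cyclopropane and fixes C3 in a single operation. The C2–C bond of this donor–acceptor cyclopropane is then broken by 2,6-dimethoxyphenol (aryl enters anti to the C3 arm), and the extra carboxyl carbon is excised to leave CH2OH. The precursor is methyl 3-(7-methoxybenzofuran-5-yl)propanoate, made from methyl dihydroferulate by iodination, Sonogashira coupling and cyclisation.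

Key step: step 4

Atom labels: benzofuran numbering (O1, C2, C3, C3a, C4–C7, C7a) is used throughout. In compound 8 the former C2 is C1a, the former C3 is C6b and the carbene carbon is C1. The target is (2S,3R), 2,3-trans.

Assumption: the (R,R) ligand is assigned to the required face by analogy with the sense it shows for styrene-type alkenes (same configuration at the benzylic carbon). Should the first run give the mirror image, the equally available (S,S) ligand is used and nothing else changes.

Design remark: the phenol introduced in step 5 is capped as its acetate for steps 7–9. A free 4-hydroxy-3,5-dimethoxyphenyl group at C2 would favour acid ionisation of the benzylic C2–O bond and would offer its O–H hydrogen to the alkyl radical.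

Step 1
Reactants: 1 methyl 3-(4-hydroxy-3-methoxyphenyl)propanoate
Product: 2 methyl 3-(4-hydroxy-3-iodo-5-methoxyphenyl)propanoate
Conditions: I2 (1.05 equiv), NaHCO3 (1.5 equiv), THF/H2O 1:1, 0 °C → rt
Reagents that add atoms: iodine, II
Why: Electrophilic aromatic iodination through the phenoxide, which directs iodine to its only free ortho position (C5) because the para position carries the side chain; NaHCO3 is too weak to saponify the methyl ester.

Step 2
Reactants: 2 methyl 3-(4-hydroxy-3-iodo-5-methoxyphenyl)propanoate; 3 trimethylsilylacetylene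
Product: 4 methyl 3-[4-hydroxy-3-methoxy-5-(trimethylsilylethynyl)phenyl]propanoate
Conditions: PdCl2(PPh3)2 (2 mol %), CuI (4 mol %), Et3N (3 equiv), THF, rt, Ar
Reagents that add atoms: none
Why: Sonogashira coupling of the aryl iodide should proceed at room temperature without protection of the phenol, and at that temperature the silylalkyne should not yet cyclise.

Step 3
Reactants: 4 methyl 3-[4-hydroxy-3-methoxy-5-(trimethylsilylethynyl)phenyl]propanoate
Product: 6 methyl 3-(7-methoxy-1-benzofuran-5-yl)propanoate, via terminal alkynylphenol 5 (not isolated)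
Conditions: K2CO3 (0.5 equiv), MeOH, rt, 1 h; then CuI (10 mol %), DMF, 65 °C, Ar
Reagents that add atoms: none
Why: Methanolysis of the alkynyl–silicon bond followed by copper-promoted 5-endo-dig cycloisomerisation (hydroalkoxylation) of the ortho-ethynylphenoxide should give the aromatic furan ring; methanol as solvent keeps the methyl ester unchanged.

Step 4
Reactants: 6 methyl 3-(7-methoxy-1-benzofuran-5-yl)propanoate; 7 tert-butyl diazoacetate
Product: 8 tert-butyl (1R,1aR,6bS)-3-methoxy-5-(3-methoxy-3-oxopropyl)-1a,6b-dihydro-1H-cyclopropa[b][1]benzofuran-1-carboxylate (cis ring fusion, exo ester)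
Conditions: (CuOTf)2·C6H6 (1 mol %), 2,2'-(propane-2,2-diyl)bis[(4R)-4-tert-butyl-4,5-dihydrooxazole] ((R,R)-tBu-box, 2.4 mol %), CH2Cl2, 0 °C → rt; 7 (2.5 equiv) added over 10 h by syringe pump
Reagents that add atoms: none
Why: The monovalent copper–bis(oxazoline) complex releases N2 from 7 to give an electrophilic copper carbene, which the enol-ether-like C2=C3 bond of the furan ring attacks in a concerted but asynchronous [2+1] addition: the C3–C1 bond leads, positive charge builds at C2 next to O1, and the C2–C1 bond then forms with release of copper. The closest known reaction type is the copper–bis(oxazoline) cyclopropanation of furans, benzofurans and enol ethers with diazoacetates. The cyclopropane closes by collapse of the developing C2 cation onto the copper-bound carbon (3-exo closure), suprafacially, so the cis ring fusion is enforced by geometry. C6b (the later C3) is set by the C2-symmetric ligand, whose tert-butyl groups leave one face of the heteroarene open to the carbene; C1a follows from C6b through the suprafacial addition; C1 is exo because the tert-butyl ester turns away from the benzo ring in the approach. The step needs site selectivity for C2=C3 over the benzenoid ring and over carbene dimerisation, which the higher nucleophilicity of the furan double bond and the slow addition of 7 should secure, and face selectivity, which rests on the ligand alone.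

Step 5
Reactants: 8 tert-butyl (1R,1aR,6bS)-3-methoxy-5-(3-methoxy-3-oxopropyl)-1a,6b-dihydro-1H-cyclopropa[b][1]benzofuran-1-carboxylate; 9 2,6-dimethoxyphenol
Product: 10 methyl 3-[(2S,3S)-3-(2-tert-butoxy-2-oxoethyl)-2-(4-hydroxy-3,5-dimethoxyphenyl)-7-methoxy-2,3-dihydro-1-benzofuran-5-yl]propanoate (2,3-trans)
Conditions: Sc(OTf)3 (10 mol %), 9 (3 equiv), CH2Cl2, 4 Å MS, −20 °C → rt
Reagents that add atoms: none
Why: Friedel–Crafts-type arylative opening of a donor–acceptor cyclopropane: Sc(OTf)3 on the ester carbonyl and the lone pair of the ring oxygen break the C1a–C1 bond to an oxocarbenium/enolate pair, and the para carbon of the phenol, used in excess to outrun loss of the C3 proton, attacks C2 on the face opposite the C3 arm, which sets C2 trans to C3 while C3 itself is not touched.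

Step 6
Reactants: 10 methyl 3-[(2S,3S)-3-(2-tert-butoxy-2-oxoethyl)-2-(4-hydroxy-3,5-dimethoxyphenyl)-7-methoxy-2,3-dihydro-1-benzofuran-5-yl]propanoate
Product: 11 methyl 3-[(2S,3S)-2-(4-acetoxy-3,5-dimethoxyphenyl)-3-(2-tert-butoxy-2-oxoethyl)-7-methoxy-2,3-dihydro-1-benzofuran-5-yl]propanoate
Conditions: Ac2O (1.5 equiv), pyridine (3 equiv), DMAP (5 mol %), CH2Cl2, 0 °C → rt
Reagents that add atoms: acetic anhydride, CC(=O)OC(C)=O
Why: DMAP-catalysed O-acylation; the acetate removes the phenolic hydrogen before the radical step and lowers the donor power of the aryl ring so that the benzylic C2–O bond should not ionise in TFA.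

Step 7
Reactants: 11 methyl 3-[(2S,3S)-2-(4-acetoxy-3,5-dimethoxyphenyl)-3-(2-tert-butoxy-2-oxoethyl)-7-methoxy-2,3-dihydro-1-benzofuran-5-yl]propanoate
Product: 12 2-[(2S,3S)-2-(4-acetoxy-3,5-dimethoxyphenyl)-7-methoxy-5-(3-methoxy-3-oxopropyl)-2,3-dihydro-1-benzofuran-3-yl]acetic acid
Conditions: TFA/CH2Cl2 1:4, 0 °C → rt
Reagents that add atoms: none
Why: Acidolysis of the tert-butyl ester by the E1 pathway (loss of the tert-butyl cation as isobutene) should leave the methyl ester and the aryl acetate, which cannot ionise in this way, intact.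

Step 8
Reactants: 12 2-[(2S,3S)-2-(4-acetoxy-3,5-dimethoxyphenyl)-7-methoxy-5-(3-methoxy-3-oxopropyl)-2,3-dihydro-1-benzofuran-3-yl]acetic acid
Product: 13 1,3-dioxoisoindolin-2-yl 2-[(2S,3S)-2-(4-acetoxy-3,5-dimethoxyphenyl)-7-methoxy-5-(3-methoxy-3-oxopropyl)-2,3-dihydro-1-benzofuran-3-yl]acetate
Conditions: N-hydroxyphthalimide (1.1 equiv), DIC (1.1 equiv), DMAP (10 mol %), CH2Cl2, rt
Reagents that add atoms: N-hydroxyphthalimide, ON1C(=O)c2ccccc2C1=O
Why: Steglich-type carbodiimide esterification converts the acid into the redox-active N-acyloxyphthalimide under neutral conditions.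

Step 9
Reactants: 13 1,3-dioxoisoindolin-2-yl 2-[(2S,3S)-2-(4-acetoxy-3,5-dimethoxyphenyl)-7-methoxy-5-(3-methoxy-3-oxopropyl)-2,3-dihydro-1-benzofuran-3-yl]acetate
Product: 15 methyl 3-[(2S,3S)-2-(4-acetoxy-3,5-dimethoxyphenyl)-7-methoxy-3-[(4,4,5,5-tetramethyl-1,3,2-dioxaborolan-2-yl)methyl]-2,3-dihydro-1-benzofuran-5-yl]propanoate, via catechol boronate 14 (not isolated)
Conditions: B2cat2 (1.25 equiv), DMAc, blue LEDs (450 nm), rt; then pinacol (4 equiv), Et3N, rt
Reagents that add atoms: bis(catecholato)diboron, B1(Oc2ccccc2O1)B1Oc2ccccc2O1; pinacol, CC(C)(O)C(C)(C)O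
Why: Photoinduced decarboxylative borylation: the electron donor–acceptor complex of the phthalimide ester with amide-ligated B2cat2 should fragment under blue light to CO2 and the primary C3–CH2 radical, which is borylated in a radical chain without involving the stereocentres, and transesterification with pinacol gives a boronate that survives chromatography.

Step 10
Reactants: 15 methyl 3-[(2S,3S)-2-(4-acetoxy-3,5-dimethoxyphenyl)-7-methoxy-3-[(4,4,5,5-tetramethyl-1,3,2-dioxaborolan-2-yl)methyl]-2,3-dihydro-1-benzofuran-5-yl]propanoate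
Product: 17 methyl 3-[(2S,3R)-2-(4-hydroxy-3,5-dimethoxyphenyl)-3-(hydroxymethyl)-7-methoxy-2,3-dihydro-1-benzofuran-5-yl]propanoate (target), via phenol boronate 16 (not isolated)
Conditions: K2CO3 (0.3 equiv), MeOH, 0 °C, 30 min; then NaBO3·4H2O (4 equiv), THF/H2O, rt; aq. NH4Cl
Reagents that add atoms: sodium perborate tetrahydrate, [Na+].[O-]OB=O.O.O.O.O
Why: Carbonate-catalysed transesterification frees the phenol, and hydroperoxide oxidation of the C–B bond (1,2-migration from boron to oxygen) should then convert CH2–B into CH2OH near pH 10, where the methyl ester survives and no stereocentre is touched.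

Compound list
1 | methyl 3-(4-hydroxy-3-methoxyphenyl)propanoate (methyl dihydroferulate) | COC(=O)CCc1ccc(O)c(OC)c1 | starting material
2 | methyl 3-(4-hydroxy-3-iodo-5-methoxyphenyl)propanoate | COC(=O)CCc1cc(I)c(O)c(OC)c1 | intermediate
3 | trimethylsilylacetylene | C#C[Si](C)(C)C | starting material
4 | methyl 3-[4-hydroxy-3-methoxy-5-(trimethylsilylethynyl)phenyl]propanoate | COC(=O)CCc1cc(OC)c(O)c(C#C[Si](C)(C)C)c1 | intermediate
5 | methyl 3-(3-ethynyl-4-hydroxy-5-methoxyphenyl)propanoate (not isolated) | COC(=O)CCc1cc(OC)c(O)c(C#C)c1 | intermediate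
6 | methyl 3-(7-methoxy-1-benzofuran-5-yl)propanoate | COC(=O)CCc1cc(OC)c2occc2c1 | intermediate
7 | tert-butyl diazoacetate | [N-]=[N+]=CC(=O)OC(C)(C)C | starting material
8 | tert-butyl (1R,1aR,6bS)-3-methoxy-5-(3-methoxy-3-oxopropyl)-1a,6b-dihydro-1H-cyclopropa[b][1]benzofuran-1-carboxylate (exo) | COC(=O)CCc1cc(OC)c2c(c1)[C@@H]1[C@@H](C(=O)OC(C)(C)C)[C@@H]1O2 | intermediate
9 | 2,6-dimethoxyphenol | COc1cccc(OC)c1O | starting material
10 | methyl 3-[(2S,3S)-3-(2-tert-butoxy-2-oxoethyl)-2-(4-hydroxy-3,5-dimethoxyphenyl)-7-methoxy-2,3-dihydro-1-benzofuran-5-yl]propanoate | COC(=O)CCc1cc(OC)c2c(c1)[C@H](CC(=O)OC(C)(C)C)[C@@H](c1cc(OC)c(O)c(OC)c1)O2 | intermediate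
11 | methyl 3-[(2S,3S)-2-(4-acetoxy-3,5-dimethoxyphenyl)-3-(2-tert-butoxy-2-oxoethyl)-7-methoxy-2,3-dihydro-1-benzofuran-5-yl]propanoate | COC(=O)CCc1cc(OC)c2c(c1)[C@H](CC(=O)OC(C)(C)C)[C@@H](c1cc(OC)c(OC(C)=O)c(OC)c1)O2 | intermediate
12 | 2-[(2S,3S)-2-(4-acetoxy-3,5-dimethoxyphenyl)-7-methoxy-5-(3-methoxy-3-oxopropyl)-2,3-dihydro-1-benzofuran-3-yl]acetic acid | COC(=O)CCc1cc(OC)c2c(c1)[C@H](CC(=O)O)[C@@H](c1cc(OC)c(OC(C)=O)c(OC)c1)O2 | intermediate
13 | 1,3-dioxoisoindolin-2-yl 2-[(2S,3S)-2-(4-acetoxy-3,5-dimethoxyphenyl)-7-methoxy-5-(3-methoxy-3-oxopropyl)-2,3-dihydro-1-benzofuran-3-yl]acetate | COC(=O)CCc1cc(OC)c2c(c1)[C@H](CC(=O)ON1C(=O)c3ccccc3C1=O)[C@@H](c1cc(OC)c(OC(C)=O)c(OC)c1)O2 | intermediate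
14 | methyl 3-[(2S,3S)-2-(4-acetoxy-3,5-dimethoxyphenyl)-3-(1,3,2-benzodioxaborol-2-ylmethyl)-7-methoxy-2,3-dihydro-1-benzofuran-5-yl]propanoate (not isolated) | COC(=O)CCc1cc(OC)c2c(c1)[C@H](CB1Oc3ccccc3O1)[C@@H](c1cc(OC)c(OC(C)=O)c(OC)c1)O2 | intermediate
15 | methyl 3-[(2S,3S)-2-(4-acetoxy-3,5-dimethoxyphenyl)-7-methoxy-3-[(4,4,5,5-tetramethyl-1,3,2-dioxaborolan-2-yl)methyl]-2,3-dihydro-1-benzofuran-5-yl]propanoate | COC(=O)CCc1cc(OC)c2c(c1)[C@H](CB1OC(C)(C)C(C)(C)O1)[C@@H](c1cc(OC)c(OC(C)=O)c(OC)c1)O2 | intermediate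
16 | methyl 3-[(2S,3S)-2-(4-hydroxy-3,5-dimethoxyphenyl)-7-methoxy-3-[(4,4,5,5-tetramethyl-1,3,2-dioxaborolan-2-yl)methyl]-2,3-dihydro-1-benzofuran-5-yl]propanoate (not isolated) | COC(=O)CCc1cc(OC)c2c(c1)[C@H](CB1OC(C)(C)C(C)(C)O1)[C@@H](c1cc(OC)c(O)c(OC)c1)O2 | intermediate
17 | methyl 3-[(2S,3R)-2-(4-hydroxy-3,5-dimethoxyphenyl)-3-(hydroxymethyl)-7-methoxy-2,3-dihydro-1-benzofuran-5-yl]propanoate | COC(=O)CCc1cc(OC)c2c(c1)[C@H](CO)[C@@H](c1cc(OC)c(O)c(OC)c1)O2 | target

Total step count: 10. Longest linear sequence: 10 steps (1 → 17); compounds 3, 7 and 9 enter as purchased.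

Steps most likely to fail

Step 4. Facial discrimination by the ligand may be insufficient, or carbene transfer to the weakly nucleophilic benzofuran may be so slow that carbene dimerisation consumes the diazo ester. Fallback (from 6, back at 8): cyclopropanation of 6 with 7 under Rh2(OAc)4 (1 mol %, CH2Cl2, rt, slow addition) should give the exo cyclopropane as a racemate. This is a 1:1 mixture of 8 and its mirror image, tert-butyl (1S,1aS,6bR)-3-methoxy-5-(3-methoxy-3-oxopropyl)-1a,6b-dihydro-1H-cyclopropa[b][1]benzofuran-1-carboxylate F1. Preparative supercritical-fluid chromatography on an amylose tris(3,5-dimethylphenylcarbamate) phase then separates the enantiomers, and 8 re-enters the route at step 5. Stereocontrol is thereby moved from the catalyst to a physical resolution.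

Step 5. Loss of the C3 proton from the oxocarbenium intermediate (aromatisation to a benzofuran-3-acetate) may outrun capture by the arene, or the phenol may be captured through oxygen instead of carbon. Fallback (from 8, back at 10): the ring is first opened with a solvent-level nucleophile. Camphorsulfonic acid (5 mol %) in MeOH at rt should give the cyclic acetal tert-butyl 2-[(3S)-2,7-dimethoxy-5-(3-methoxy-3-oxopropyl)-2,3-dihydro-1-benzofuran-3-yl]acetate F2 as a mixture of C2 epimers. The acetal is then ionised at low temperature (BF3·OEt2, 9 in excess, CH2Cl2, −40 → 0 °C) in a Friedel–Crafts C-arylation of the kind used for aryl C-glycosides. No enolate is present as an internal base, and the aryl group again enters anti to the C3 arm to give 10.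

Step 9. The primary radical may leak before boron capture, either by β-scission of the C3–C2 bond (opening the dihydrofuran ring to a benzylic α-aryloxy radical) or by hydrogen abstraction. Fallback (from 13, back at 17): the radical is trapped at a near diffusion-controlled rate by a nitroxide. Ru(bpy)3Cl2 (1 mol %), Hantzsch ester and TEMPO in DMF under blue LEDs should give the alkoxyamine methyl 3-[(2S,3R)-2-(4-acetoxy-3,5-dimethoxyphenyl)-7-methoxy-3-{[(2,2,6,6-tetramethylpiperidin-1-yl)oxy]methyl}-2,3-dihydro-1-benzofuran-5-yl]propanoate F3. Zn in AcOH/THF/H2O at 50 °C cleaves the N–O bond to methyl 3-[(2S,3R)-2-(4-acetoxy-3,5-dimethoxyphenyl)-3-(hydroxymethyl)-7-methoxy-2,3-dihydro-1-benzofuran-5-yl]propanoate F4. K2CO3 (0.3 equiv) in MeOH at 0 °C then removes the aryl acetate to give 17, so the C–O bond is formed directly and the boron stage is bypassed.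

Further compounds
F1 | step 4 | tert-butyl (1S,1aS,6bR)-3-methoxy-5-(3-methoxy-3-oxopropyl)-1a,6b-dihydro-1H-cyclopropa[b][1]benzofuran-1-carboxylate (mirror image of 8, second component of the racemate) | COC(=O)CCc1cc(OC)c2c(c1)[C@H]1[C@H](C(=O)OC(C)(C)C)[C@H]1O2
F2 | step 5 | tert-butyl 2-[(3S)-2,7-dimethoxy-5-(3-methoxy-3-oxopropyl)-2,3-dihydro-1-benzofuran-3-yl]acetate (mixture of C2 epimers) | COC(=O)CCc1cc(OC)c2c(c1)[C@H](CC(=O)OC(C)(C)C)C(OC)O2
F3 | step 9 | methyl 3-[(2S,3R)-2-(4-acetoxy-3,5-dimethoxyphenyl)-7-methoxy-3-{[(2,2,6,6-tetramethylpiperidin-1-yl)oxy]methyl}-2,3-dihydro-1-benzofuran-5-yl]propanoate | COC(=O)CCc1cc(OC)c2c(c1)[C@H](CON1C(C)(C)CCCC1(C)C)[C@@H](c1cc(OC)c(OC(C)=O)c(OC)c1)O2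
F4 | step 9 | methyl 3-[(2S,3R)-2-(4-acetoxy-3,5-dimethoxyphenyl)-3-(hydroxymethyl)-7-methoxy-2,3-dihydro-1-benzofuran-5-yl]propanoate | COC(=O)CCc1cc(OC)c2c(c1)[C@H](CO)[C@@H](c1cc(OC)c(OC(C)=O)c(OC)c1)O2
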